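(The data stem from a simulated flask with made-up constants; scatter was added.)

The meeting opened on E.

| flask | L | J | E | remark | time |
|---|---|---|---|---|---|
| alpha | 0.022 M | 0.0264 M | 0.0077 M | run made earlier |  |
| beta | 0.022 M | 0.0264 M | 0.042 M | run made earlier |  |
| eta | 0.022 M | 0.0264 M | 0.11 M | run made earlier |  |
| west | 0.022 M | 0.0264 M | 0.0100 M |  | 30 min |
| east | 0.022 M | 0.0264 M | 0.0200 M |  | 30 min |
| north-east | 0.022 M | 0.0264 M | 0.0400 M |  | 30 min |
| south-west | 0.022 M | 0.0264 M | 0.0800 M |  | 30 min |
| north | 0.022 M | 0.0264 M | 0.150 M |  | 30 min |

- alpha (time / min: Q / %, L / %): 1.33: 0.3, 94.8; 2.50: 1.3, 91.4; 4.00: 0.5, 90.0; 8.00: 0, 84.8; 15.0: 0.6, 79.7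
- beta (time / min: Q / %, L / %): 3.00: 0, 60.7; 6.00: 2.1, 43.7; 10.0: 6.1, 30.6; 12.0: 8.0, 28.3; 15.0: 8.5, 23.9
- eta (time / min: Q / %, L / %): 1.33: 0, 50.0; 4.00: 4.0, 18.7; 8.00: 12.4, 1.8; 10.0: 13.7, 3.0; 15.0: 21.5, 1.9

(readings scatter by 1 percentage point)

- percentages count the L that a species holds: one X counts as two
- Q is meant together with its D
- the numbers in the tables scatter with a standard deviation of 1 percentage point
- steps that have been proposed: L + E -> G; E + J -> Z; G + Z -> Q; 2 G -> X; E + Q <-> D
- the concentration of Q that is asked is that of its free form alone
- "hardly changes" means that all values lie within two and a half points (for a concentration: within two and a half percent of the largest)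

- [Q] (only what is free in solution) at the end for west, east, north-east, south-west, north, in this order
- how that number moves from the first to the last of them (falls, then rises / rises all the way / falls all the way / rises, then falls / hardly changes)

The chair recalled the proposed steps: L takes E to give G, J takes E to give Z, G and Z give Q, two G give X, and Q binds E reversibly as D. The plant chemist set the charges of E against the demand: L and J together ask for 0.0484 M of it to become G and Z, and this demand lies between north-east and south-west.

The kineticist answered that a demand does not say how a short charge is divided, but that the two rates can be integrated in closed form: each of L and J is lost first order in itself at the same [E], so dividing one rate by the other cancels [E] and time. She read from alpha the selectivity factor, the logarithm of the fraction of J left over the logarithm of the fraction of L left. With L at 79.7 % after 15.0 min, and taking the whole 0.0077 M of E as consumed by then, J had received 0.003234 M, which gives s = 0.576.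

The plant chemist objected that L in alpha still lost 5.1 percentage points over the last interval, and she granted that E still present at that time means a smaller s than this one, which is in any case a reading with the scatter of its readings.

She then committed herself on west, where the charge falls short of the demand: by her estimate, with E dividing as [L] against s[J], L gives up about 26.9 % of its charge and J makes about 0.00436 M of Z, and since each Q takes one Z she expected Q in west to stay below about that figure. She expected free [Q] to climb as E approaches the demand, then to fall as excess E binds Q as D, north holding 0.102 M beyond the demand.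

The forecast gave 3.000 × 10⁻⁴ M, 0.0015 M, 0.0048 M, 0.0049 M and 0.0029 M, so rises, then falls, reasoning that “Total Q therefore rises but saturates”.

The flasks gave free [Q] of 5.51 × 10⁻⁴ M, 0.00163 M, 0.00367 M, 0.00338 M and 0.00177 M, so rises, then falls, the row turning at 0.054 M of E.

    L + E → G (k = 0.0850 /M/s)
    E + J → Z (k = 0.0540 /M/s)
    G + Z → Q (k = 0.0250 /M/s)
    2 G → X (k = 0.0390 /M/s)
    E + Q ⇌ D, settled at all times (K = 32.0 /M)

In west at 30.0 min, L stood at 75.0 % of its charge, from which s gives 84.7 % of J, and J stood at 83.3 %. In north-east at 30.0 min, L stood at 17.3 %, from which s gives 36.4 % of J, and J stood at 32.8 %.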